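**Plan**
1. Retrosynthesis: the three MOM ethers are removed last; ring C is then cut at ring A twice, at the aryl ether bond O1–C8a and at the ketone bond C4–C4a, giving a ring A aryne and a C2–C3–C4 chain already fixed to ring B.
2. Enabling feature: in ring A, O1 (on C8a) and the C4 carbonyl (on C4a) sit on neighbouring carbons, and the C5 oxygen flanks C4a while C8 bears H. An aryne across C4a–C8a therefore takes the C2 alkoxide at C8a and the acyl carbon at C4a.
3. Forward, ring A fragment: resorcinol → bis-MOM ether → C-prenylation between the oxygens → C–H borylation/oxidation → ortho-bromination → retro-Brook/triflation to the ortho-silylaryl triflate. Its precursor phenol is C2v-symmetric, so only one aryne can form and the prenyl group must end at C6.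
4. Forward, ring B fragment and union: methyl 3,5-dibromo-4-hydroxybenzoate → MOM ether → double Stille prenylation → Claisen condensation to the β-keto amide → transfer hydrogenation → O-silylation. Fluoride then joins the fragments: O-arylation, and ring C closes when the aryl anion attacks the amide (C4–C4a).
5. Stereochemistry: C2 (R) is set by Noyori–Ikariya transfer hydrogenation with the (R,R) catalyst and is carried through with retention. The ketone stays masked as a hemiaminal alkoxide while base is present, so ring C cannot open.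

Key step: step 11

Assumption: the C2 descriptor of the given SMILES is read as R (O1 > aryl > C3), the antipode of the common (2S)-flavanones, and the route is set accordingly.
Abbreviations: MOM = methoxymethyl; prenyl = 3-methylbut-2-en-1-yl; TsDPEN = N-tosyl-1,2-diphenylethane-1,2-diamine.

**Route**

Step 1
Reactants: 1 resorcinol
Product: 2 1,3-bis(methoxymethoxy)benzene
Conditions: MOMCl (2.4 equiv), K2CO3, acetone, 0 °C to rt
Reagents that add atoms: chloromethyl methyl ether, COCCl
Why: Williamson-type O-alkylation of both phenols with the reactive α-chloro ether gives the bis-acetal, which later serves as the directing group for metalation.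

Step 2
Reactants: 2 1,3-bis(methoxymethoxy)benzene
Product: 4 1,3-bis(methoxymethoxy)-2-(3-methylbut-2-en-1-yl)benzene, via aryllithium 3 (not isolated)
Conditions: n-BuLi, THF, 0 °C to rt; then CuI (10 mol %), prenyl bromide, −78 °C to rt
Reagents that add atoms: 1-bromo-3-methylbut-2-ene, CC(C)=CCBr
Why: Directed ortho-metalation, in which the two OMOM groups together direct lithiation to the carbon between them, followed by copper-assisted allylic substitution at the primary carbon of prenyl bromide, should give the linear prenyl group.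

Step 3
Reactants: 4 1,3-bis(methoxymethoxy)-2-(3-methylbut-2-en-1-yl)benzene
Product: 6 3,5-bis(methoxymethoxy)-4-(3-methylbut-2-en-1-yl)phenol, via aryl pinacol boronate 5 (not isolated)
Conditions: [Ir(OMe)(cod)]2 (1.5 mol %), 4,4'-di-tert-butyl-2,2'-bipyridine (3 mol %), B2pin2 (1.0 equiv), THF, 80 °C; then aq. NaOH, H2O2, 0 °C
Reagents that add atoms: hydrogen peroxide, OO
Why: Iridium-catalysed aromatic C–H borylation is sterically controlled and should take the only ring C–H without an ortho substituent (para to the prenyl group), and one-pot oxidation of the boronate with alkaline peroxide, which leaves an isolated trisubstituted alkene alone, gives the symmetric phenol.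

Step 4
Reactants: 6 3,5-bis(methoxymethoxy)-4-(3-methylbut-2-en-1-yl)phenol
Product: 7 2-bromo-3,5-bis(methoxymethoxy)-4-(3-methylbut-2-en-1-yl)phenol
Conditions: NBS (1.0 equiv), CH2Cl2, −78 °C
Reagents that add atoms: N-bromosuccinimide, O=C1CCC(=O)N1Br
Why: Electrophilic aromatic bromination of a tri-oxygenated ring is far faster than attack on the alkene at low temperature, the two open ring positions are equivalent by symmetry, and one equivalent of reagent should stop at the monobromide.

Step 5
Reactants: 7 2-bromo-3,5-bis(methoxymethoxy)-4-(3-methylbut-2-en-1-yl)phenol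
Product: 11 3,5-bis(methoxymethoxy)-4-(3-methylbut-2-en-1-yl)-2-(trimethylsilyl)phenyl trifluoromethanesulfonate, via aryl silyl ether 8 (not isolated), via aryllithium 9 (not isolated), via lithium silylphenolate 10 (not isolated)
Conditions: (Me3Si)2NH, THF, 65 °C, then evaporation; n-BuLi, THF, −78 °C; then Tf2O, −78 °C to rt
Reagents that add atoms: hexamethyldisilazane, C[Si](C)(C)N[Si](C)(C)C; trifluoromethanesulfonic anhydride, O=S(=O)(OS(=O)(=O)C(F)(F)F)C(F)(F)F
Why: O-silylation, bromine–lithium exchange and a 1,3 O-to-C silyl shift (retro-Brook rearrangement) give the ortho-silyl phenolate, which is triflated in the same flask, the standard one-pot route from ortho-bromophenols to ortho-silylaryl triflates.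

Step 6
Reactants: 12 methyl 3,5-dibromo-4-hydroxybenzoate
Product: 13 methyl 3,5-dibromo-4-(methoxymethoxy)benzoate
Conditions: MOMCl, K2CO3, DMF, 0 °C to rt
Reagents that add atoms: chloromethyl methyl ether, COCCl
Why: The acidic 2,6-dibromophenol is readily O-alkylated by the unhindered α-chloro ether (Williamson-type protection).

Step 7
Reactants: 13 methyl 3,5-dibromo-4-(methoxymethoxy)benzoate
Product: 14 methyl 4-(methoxymethoxy)-3,5-bis(3-methylbut-2-en-1-yl)benzoate
Conditions: tributyl(3-methylbut-2-en-1-yl)stannane (2.5 equiv), Pd(PPh3)4 (5 mol %), DMF, 100 °C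
Reagents that add atoms: tributyl(3-methylbut-2-en-1-yl)stannane, CCCC[Sn](CCCC)(CCCC)CC=C(C)C
Why: Twofold Stille coupling, in which the para ester speeds oxidative addition and reductive elimination at the less hindered allyl terminus should give the linear prenyl groups.

Step 8
Reactants: 14 methyl 4-(methoxymethoxy)-3,5-bis(3-methylbut-2-en-1-yl)benzoate
Product: 16 3-[4-(methoxymethoxy)-3,5-bis(3-methylbut-2-en-1-yl)phenyl]-N,N-dimethyl-3-oxopropanamide, via lithium enolate 15 (not isolated)
Conditions: N,N-dimethylacetamide (2.2 equiv), LiN(i-Pr)2 (2.2 equiv), THF, −78 °C; then 14, −78 to 0 °C; then AcOH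
Reagents that add atoms: N,N-dimethylacetamide, CC(=O)N(C)C
Why: Crossed Claisen condensation of the amide enolate with the non-enolisable aryl ester, driven by deprotonation of the β-keto amide by the second equivalent of base.

Step 9
Reactants: 16 3-[4-(methoxymethoxy)-3,5-bis(3-methylbut-2-en-1-yl)phenyl]-N,N-dimethyl-3-oxopropanamide
Product: 17 (3R)-3-hydroxy-3-[4-(methoxymethoxy)-3,5-bis(3-methylbut-2-en-1-yl)phenyl]-N,N-dimethylpropanamide
Conditions: RuCl[(R,R)-TsDPEN](p-cymene) (1 mol %), HCO2H/Et3N (5:2), CH2Cl2, 30 °C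
Reagents that add atoms: none
Why: Noyori–Ikariya asymmetric transfer hydrogenation of an aryl ketone, in which the (R,R) catalyst should deliver hydride to the Si face (aryl as the large group, as with acetophenone) and so set the R carbinol that becomes C2, while alkenes and acetals are untouched.

Step 10
Reactants: 17 (3R)-3-hydroxy-3-[4-(methoxymethoxy)-3,5-bis(3-methylbut-2-en-1-yl)phenyl]-N,N-dimethylpropanamide
Product: 18 (3R)-3-[4-(methoxymethoxy)-3,5-bis(3-methylbut-2-en-1-yl)phenyl]-N,N-dimethyl-3-[(trimethylsilyl)oxy]propanamide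
Conditions: 1-(trimethylsilyl)imidazole, CH2Cl2, 0 °C to rt
Reagents that add atoms: 1-(trimethylsilyl)imidazole, C[Si](C)(C)n1ccnc1
Why: Neutral O-silylation removes the only acidic proton, so that fluoride can later release the alkoxide without any O–H in the flask, and it does not touch the benzylic stereocenter.

Step 11
Reactants: 18 (3R)-3-[4-(methoxymethoxy)-3,5-bis(3-methylbut-2-en-1-yl)phenyl]-N,N-dimethyl-3-[(trimethylsilyl)oxy]propanamide; 11 3,5-bis(methoxymethoxy)-4-(3-methylbut-2-en-1-yl)-2-(trimethylsilyl)phenyl trifluoromethanesulfonate (1.5 equiv)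
Product: 23 (2R)-5,7-bis(methoxymethoxy)-2-[4-(methoxymethoxy)-3,5-bis(3-methylbut-2-en-1-yl)phenyl]-6-(3-methylbut-2-en-1-yl)-2,3-dihydro-4H-chromen-4-one, via cesium alkoxide 19 (not isolated), via aryne 20 (not isolated), via arylcesium ether 21 (not isolated), via hemiaminal alkoxide 22 (not isolated)
Conditions: CsF (4 equiv), 18-crown-6 (2 equiv), THF, 0 °C to rt; then AcOH, 0 °C, aqueous work-up
Reagents that add atoms: none
Why: Proposed new method: fluoride strips the O-silyl group of 18 and the C-silyl group of 11, so that the proton-free cesium alkoxide 19 meets aryne 20 (triple bond between the future C4a and C8a); 19 should add at the future C8a, the aryne carbon remote from the OMOM group, because the inductively withdrawing C5 oxygen beside the triple bond distorts it so that attack comes at the far carbon and the negative charge develops next to that oxygen, and the H on C8 makes the same carbon the less hindered one, giving arylcesium 21. The carbanion at C4a then attacks the dimethylamide carbonyl in a 6-exo-trig closure that forms the C4–C4a bond and ring C; the resulting hemiaminal alkoxide 22 cannot expel dimethylamide, so the ketone is set free only by the acetic acid quench, after the base has been neutralised. The closest known reaction type is the CsF-mediated annulation of arynes with ortho-hydroxybenzoate esters to xanthones (O-arylation, then intramolecular acyl capture by the aryl anion), together with aryne insertion into amide C–N bonds, which shows aryne-derived aryl anions adding to amide carbonyls; new here are the aliphatic secondary alkoxide as nucleophile and the saturated two-carbon link to the acyl group. No stereocenter is created in 23: C2 stems from step 9 and none of its bonds is made or broken, so the R configuration should be retained, and the transient hemiaminal carbon becomes the carbonyl. The step needs regioselective addition to the aryne (secured by the OMOM/H pair flanking the triple bond and by the symmetry of phenol 6, which allows one aryne only and puts the prenyl group at C6), ring closure faster than protonation of 21 (secured by the silyl ether, which leaves no O–H, and by THF, which has no acidic C–H), and no retro-oxa-Michael opening of ring C (secured by the amide, since 22 has no enolisable ketone while fluoride is present).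

Step 12
Reactants: 23 (2R)-5,7-bis(methoxymethoxy)-2-[4-(methoxymethoxy)-3,5-bis(3-methylbut-2-en-1-yl)phenyl]-6-(3-methylbut-2-en-1-yl)-2,3-dihydro-4H-chromen-4-one
Product: 24 (2R)-5,7-dihydroxy-2-[4-hydroxy-3,5-bis(3-methylbut-2-en-1-yl)phenyl]-6-(3-methylbut-2-en-1-yl)-2,3-dihydro-4H-chromen-4-one
Conditions: 3 M aq. HCl, MeOH, 40 °C, stopped as soon as the last acetal is gone
Reagents that add atoms: none
Why: Acid-catalysed acetal exchange with methanol cleaves the three MOM ethers under conditions used for ortho-prenylated phenols, mild enough that chroman formation from the prenyl groups should stay slow, and C2 is not at risk because flavanone ring opening is a base-mediated process.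

**Compound list**
1 | resorcinol (benzene-1,3-diol) | Oc1cccc(O)c1 | starting material
2 | 1,3-bis(methoxymethoxy)benzene | COCOc1cccc(OCOC)c1 | intermediate
3 | 2,6-bis(methoxymethoxy)phenyllithium | [Li]c1c(OCOC)cccc1OCOC | intermediate (not isolated)
4 | 1,3-bis(methoxymethoxy)-2-(3-methylbut-2-en-1-yl)benzene | COCOc1cccc(OCOC)c1CC=C(C)C | intermediate
5 | 2-[3,5-bis(methoxymethoxy)-4-(3-methylbut-2-en-1-yl)phenyl]-4,4,5,5-tetramethyl-1,3,2-dioxaborolane | COCOc1cc(B2OC(C)(C)C(C)(C)O2)cc(OCOC)c1CC=C(C)C | intermediate (not isolated)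
6 | 3,5-bis(methoxymethoxy)-4-(3-methylbut-2-en-1-yl)phenol | COCOc1cc(O)cc(OCOC)c1CC=C(C)C | intermediate
7 | 2-bromo-3,5-bis(methoxymethoxy)-4-(3-methylbut-2-en-1-yl)phenol | COCOc1cc(O)c(Br)c(OCOC)c1CC=C(C)C | intermediate
8 | [2-bromo-3,5-bis(methoxymethoxy)-4-(3-methylbut-2-en-1-yl)phenoxy]trimethylsilane | COCOc1cc(O[Si](C)(C)C)c(Br)c(OCOC)c1CC=C(C)C | intermediate (not isolated)
9 | 2,4-bis(methoxymethoxy)-3-(3-methylbut-2-en-1-yl)-6-[(trimethylsilyl)oxy]phenyllithium | COCOc1cc(O[Si](C)(C)C)c([Li])c(OCOC)c1CC=C(C)C | intermediate (not isolated)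
10 | lithium 3,5-bis(methoxymethoxy)-4-(3-methylbut-2-en-1-yl)-2-(trimethylsilyl)phenolate | COCOc1cc([O-])c([Si](C)(C)C)c(OCOC)c1CC=C(C)C.[Li+] | intermediate (not isolated)
11 | 3,5-bis(methoxymethoxy)-4-(3-methylbut-2-en-1-yl)-2-(trimethylsilyl)phenyl trifluoromethanesulfonate | COCOc1cc(OS(=O)(=O)C(F)(F)F)c([Si](C)(C)C)c(OCOC)c1CC=C(C)C | intermediate
12 | methyl 3,5-dibromo-4-hydroxybenzoate | COC(=O)c1cc(Br)c(O)c(Br)c1 | starting material
13 | methyl 3,5-dibromo-4-(methoxymethoxy)benzoate | COC(=O)c1cc(Br)c(OCOC)c(Br)c1 | intermediate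
14 | methyl 4-(methoxymethoxy)-3,5-bis(3-methylbut-2-en-1-yl)benzoate | COC(=O)c1cc(CC=C(C)C)c(OCOC)c(CC=C(C)C)c1 | intermediate
15 | lithium (Z)-3-(dimethylamino)-1-[4-(methoxymethoxy)-3,5-bis(3-methylbut-2-en-1-yl)phenyl]-3-oxoprop-1-en-1-olate | CN(C)C(=O)/C=C(\[O-])c1cc(CC=C(C)C)c(OCOC)c(CC=C(C)C)c1.[Li+] | intermediate (not isolated)
16 | 3-[4-(methoxymethoxy)-3,5-bis(3-methylbut-2-en-1-yl)phenyl]-N,N-dimethyl-3-oxopropanamide | CN(C)C(=O)CC(=O)c1cc(CC=C(C)C)c(OCOC)c(CC=C(C)C)c1 | intermediate
17 | (3R)-3-hydroxy-3-[4-(methoxymethoxy)-3,5-bis(3-methylbut-2-en-1-yl)phenyl]-N,N-dimethylpropanamide | CN(C)C(=O)C[C@@H](O)c1cc(CC=C(C)C)c(OCOC)c(CC=C(C)C)c1 | intermediate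
18 | (3R)-3-[4-(methoxymethoxy)-3,5-bis(3-methylbut-2-en-1-yl)phenyl]-N,N-dimethyl-3-[(trimethylsilyl)oxy]propanamide | CN(C)C(=O)C[C@@H](O[Si](C)(C)C)c1cc(CC=C(C)C)c(OCOC)c(CC=C(C)C)c1 | intermediate
19 | cesium (1R)-3-(dimethylamino)-1-[4-(methoxymethoxy)-3,5-bis(3-methylbut-2-en-1-yl)phenyl]-3-oxopropan-1-olate | CN(C)C(=O)C[C@@H]([O-])c1cc(CC=C(C)C)c(OCOC)c(CC=C(C)C)c1.[Cs+] | intermediate (not isolated)
20 | 3,5-bis(methoxymethoxy)-4-(3-methylbut-2-en-1-yl)benzyne (1,2-didehydrobenzene, OMOM on C3 and C5, prenyl on C4) | COCOC1=C(CC=C(C)C)C(OCOC)=CC#C1 | intermediate (not isolated)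
21 | cesium 2-{(1R)-3-(dimethylamino)-1-[4-(methoxymethoxy)-3,5-bis(3-methylbut-2-en-1-yl)phenyl]-3-oxopropoxy}-4,6-bis(methoxymethoxy)-5-(3-methylbut-2-en-1-yl)benzen-1-ide | CN(C)C(=O)C[C@@H](Oc1cc(OCOC)c(CC=C(C)C)c(OCOC)[c-]1)c1cc(CC=C(C)C)c(OCOC)c(CC=C(C)C)c1.[Cs+] | intermediate (not isolated)
22 | cesium (2R)-4-(dimethylamino)-5,7-bis(methoxymethoxy)-2-[4-(methoxymethoxy)-3,5-bis(3-methylbut-2-en-1-yl)phenyl]-6-(3-methylbut-2-en-1-yl)-3,4-dihydro-2H-chromen-4-olate (C4 unassigned) | COCOc1c(CC=C(C)C)cc(cc1CC=C(C)C)[C@H]1CC([O-])(N(C)C)c2c(OCOC)c(CC=C(C)C)c(OCOC)cc2O1.[Cs+] | intermediate (not isolated)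
23 | (2R)-5,7-bis(methoxymethoxy)-2-[4-(methoxymethoxy)-3,5-bis(3-methylbut-2-en-1-yl)phenyl]-6-(3-methylbut-2-en-1-yl)-2,3-dihydro-4H-chromen-4-one | COCOc1c(CC=C(C)C)cc(cc1CC=C(C)C)[C@H]1CC(=O)c2c(OCOC)c(CC=C(C)C)c(OCOC)cc2O1 | intermediate
24 | (2R)-5,7-dihydroxy-2-[4-hydroxy-3,5-bis(3-methylbut-2-en-1-yl)phenyl]-6-(3-methylbut-2-en-1-yl)-2,3-dihydro-4H-chromen-4-one | CC(C)=CCc1cc([C@H]2CC(=O)c3c(cc(O)c(CC=C(C)C)c3O)O2)cc(CC=C(C)C)c1O | target

**Count**
Total steps: 12. Longest linear sequence: 7 steps (12 → 13 → 14 → 16 → 17 → 18 → 23 → 24; the branch from 1 reaches 11 in 5 steps and joins at step 11).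

**Steps most likely to fail**

Step 11 (bears the label). What may go wrong:
- protonation of the aryl anion before it reaches the amide, which leaves an open aryl ether;
- retro-aldol cleavage or elimination of the naked alkoxide;
- consumption of the aryne by fluoride or by a second addition to the product.

The fallback uses known reactions only, sets out from 16 and 6 and comes back at 23. Ketone 16 would be reduced with the enantiomeric catalyst RuCl[(S,S)-TsDPEN](p-cymene) in HCO2H/Et3N to (3S)-3-hydroxy-3-[4-(methoxymethoxy)-3,5-bis(3-methylbut-2-en-1-yl)phenyl]-N,N-dimethylpropanamide F1. Mitsunobu etherification of F1 with phenol 6 (PPh3, diisopropyl azodicarboxylate, toluene, 0 °C) should give, with inversion, (3R)-3-[3,5-bis(methoxymethoxy)-4-(3-methylbut-2-en-1-yl)phenoxy]-3-[4-(methoxymethoxy)-3,5-bis(3-methylbut-2-en-1-yl)phenyl]-N,N-dimethylpropanamide F2. F2 is also the compound that protonation of 21 would leave, so material from a partly failed key step could be fed in here. Activation of the amide of F2 with Tf2O and 2-chloropyridine (CH2Cl2, −78 to 0 °C) should bring about an intramolecular Vilsmeier–Haack-type acylation at either of the two equivalent positions ortho to the ether oxygen, giving (2R)-N-{5,7-bis(methoxymethoxy)-2-[4-(methoxymethoxy)-3,5-bis(3-methylbut-2-en-1-yl)phenyl]-6-(3-methylbut-2-en-1-yl)-2,3-dihydro-4H-chromen-4-ylidene}-N-methylmethanaminium trifluoromethanesulfonate F3. Hydrolysis of F3 with cold aqueous NaHCO3 gives 23.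

Step 7. What may go wrong:
- stalling after the first coupling at the hindered positions beside the OMOM group;
- allyl transposition on palladium, which would give 1,1-dimethylallyl groups;
- protodestannylation of the reagent.

The fallback sets out from 13 and comes back at 14. Twofold Stille coupling of 13 with allyltributylstannane (Pd(PPh3)4, DMF, 90 °C), where no allyl transposition can matter, would give methyl 4-(methoxymethoxy)-3,5-di(prop-2-en-1-yl)benzoate F4. Cross-metathesis of F4 with 2-methylbut-2-ene (second-generation Grubbs catalyst, RuCl2(H2IMes)(PCy3)(=CHPh), CH2Cl2, 40 °C) then turns both allyl groups into prenyl groups and gives 14.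

Step 4. What may go wrong:
- bromination of the prenyl double bond;
- ipso attack para to the hydroxyl group with dienone formation;
- a second bromination.

The fallback avoids any electrophilic halogen, sets out from 6 and comes back at 11, so it replaces steps 4 and 5. Phenol 6 would be carbamoylated (NaH, ClC(O)NEt2, THF) to 3,5-bis(methoxymethoxy)-4-(3-methylbut-2-en-1-yl)phenyl N,N-diethylcarbamate F5. Directed ortho-metalation between the carbamate and an OMOM group (s-BuLi, TMEDA, THF, −78 °C; then Me3SiCl) would give 3,5-bis(methoxymethoxy)-4-(3-methylbut-2-en-1-yl)-2-(trimethylsilyl)phenyl N,N-diethylcarbamate F6. Reductive cleavage of the carbamate (LiAlH4, THF, 0 °C) would give 3,5-bis(methoxymethoxy)-4-(3-methylbut-2-en-1-yl)-2-(trimethylsilyl)phenol F7. Triflation of F7 (Tf2O, pyridine, CH2Cl2, 0 °C) gives 11.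

**Further compounds**
F1 | step 11 | (3S)-3-hydroxy-3-[4-(methoxymethoxy)-3,5-bis(3-methylbut-2-en-1-yl)phenyl]-N,N-dimethylpropanamide | CN(C)C(=O)C[C@H](O)c1cc(CC=C(C)C)c(OCOC)c(CC=C(C)C)c1
F2 | step 11 | (3R)-3-[3,5-bis(methoxymethoxy)-4-(3-methylbut-2-en-1-yl)phenoxy]-3-[4-(methoxymethoxy)-3,5-bis(3-methylbut-2-en-1-yl)phenyl]-N,N-dimethylpropanamide | CN(C)C(=O)C[C@@H](Oc1cc(OCOC)c(CC=C(C)C)c(OCOC)c1)c1cc(CC=C(C)C)c(OCOC)c(CC=C(C)C)c1
F3 | step 11 | (2R)-N-{5,7-bis(methoxymethoxy)-2-[4-(methoxymethoxy)-3,5-bis(3-methylbut-2-en-1-yl)phenyl]-6-(3-methylbut-2-en-1-yl)-2,3-dihydro-4H-chromen-4-ylidene}-N-methylmethanaminium trifluoromethanesulfonate | C[N+](C)=C1C[C@H](c2cc(CC=C(C)C)c(OCOC)c(CC=C(C)C)c2)Oc2cc(OCOC)c(CC=C(C)C)c(OCOC)c21.[O-]S(=O)(=O)C(F)(F)F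
F4 | step 7 | methyl 4-(methoxymethoxy)-3,5-di(prop-2-en-1-yl)benzoate | COC(=O)c1cc(CC=C)c(OCOC)c(CC=C)c1
F5 | step 4 | 3,5-bis(methoxymethoxy)-4-(3-methylbut-2-en-1-yl)phenyl N,N-diethylcarbamate | CCN(CC)C(=O)Oc1cc(OCOC)c(CC=C(C)C)c(OCOC)c1
F6 | step 4 | 3,5-bis(methoxymethoxy)-4-(3-methylbut-2-en-1-yl)-2-(trimethylsilyl)phenyl N,N-diethylcarbamate | CCN(CC)C(=O)Oc1cc(OCOC)c(CC=C(C)C)c(OCOC)c1[Si](C)(C)C
F7 | step 4 | 3,5-bis(methoxymethoxy)-4-(3-methylbut-2-en-1-yl)-2-(trimethylsilyl)phenol | Oc1cc(OCOC)c(CC=C(C)C)c(OCOC)c1[Si](C)(C)C
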